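**Plan**
- Cuts (carotenoid numbering): C15–C15' (Stille) gives two C20 halves; each half is cut at C10=C11 (Horner–Wadsworth–Emmons with a C5 dienyl phosphonate, stannylated for the ring A half and iodinated for the ring B half) and at C8=C9 (Wittig); ring B is cut at C6'=C7' (ethynylation, Meyer–Schuster); ring A is cut at C5–C6 (carbocupration of an ynoate) and at the ring bond C3–C4.
- Forward: a lactone gives the open-chain bromo dienoate 8; ring A then closes by a radical Heck cyclisation that joins the CH2Br carbon (C3) to the isopropenyl CH2 (C4); ring B comes from a preformed cyclohexanone; both C11 aldehydes are extended to C20 and united last.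
- Enabling feature: in ring A, C4 is the unsubstituted δ-terminus of the dienoate C4=C5–C6=C7–C8(=O), and C3 hangs from C6 through the quaternary C1; a C3 radical is therefore set up for 6-endo closure at C4, and the methyl-bearing C5 restores C4=C5 by loss of a C4 hydrogen.
- Stereochemistry: C5' (S) from RAMP-hydrazone methylation; 6E from syn-carbocupration; 6'E from the thermodynamically preferred Meyer–Schuster enal; chain E from Wittig and Horner–Wadsworth–Emmons steps; retention in iododestannylation and Stille coupling.

Key step: step 6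

Remark: the target is read as (5'S,6E,6'E)-4,5'-retro-β,β-carotene with an all-E chain; ring A is C1 (CMe2), C2, C3, C4 (ring CH=), C5 (CMe), C6 (ring carbon of the exocyclic double bond), the chain is C7–C15, and ring B with its half-chain is primed.

**Ring A half**

Step 1
Reactants: 1 3,3-dimethyloxolan-2-one
Product: 2 3,3-dimethyloxolan-2-ol
Conditions: i-Bu2AlH (1.1 equiv), CH2Cl2, −78 °C; aq. potassium sodium tartrate
Reagents that add atoms: none
Why: Partial lactone reduction with i-Bu2AlH at −78 °C should stop at the lactol, the masked α-quaternary aldehyde whose carbonyl carbon becomes C6.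

Step 2
Reactants: 2 3,3-dimethyloxolan-2-ol
Product: 3 3,3-dimethylpent-4-yn-1-ol
Conditions: dimethyl (1-diazo-2-oxopropyl)phosphonate, K2CO3, MeOH, 0 °C → rt
Reagents that add atoms: dimethyl (1-diazo-2-oxopropyl)phosphonate, CC(=O)C(=[N+]=[N-])P(=O)(OC)OC
Why: Seyferth–Gilbert homologation in the Ohira–Bestmann form acts on the open hydroxy-aldehyde tautomer, which is non-enolisable, and the new alkyne carbon becomes C7.

Step 3
Reactants: 3 3,3-dimethylpent-4-yn-1-ol
Product: 4 5-bromo-3,3-dimethylpent-1-yne
Conditions: CBr4, PPh3, CH2Cl2, 0 °C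
Reagents that add atoms: carbon tetrabromide, BrC(Br)(Br)Br
Why: Appel bromination converts the primary alcohol into the C3 bromide, the later radical precursor, without touching the alkyne.

Step 4
Reactants: 4 5-bromo-3,3-dimethylpent-1-yne
Product: 6 ethyl 6-bromo-4,4-dimethylhex-2-ynoate, via lithium acetylide 5 (not isolated)
Conditions: n-BuLi (1.0 equiv), THF, −78 °C; then ClCO2Et, −78 → 0 °C
Reagents that add atoms: ethyl chloroformate, CCOC(Cl)=O
Why: Acetylide acylation with a chloroformate gives the ynoate; deprotonation is much faster than attack on the primary bromide at −78 °C, and the acetylide cannot reach the bromide intramolecularly.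

Step 5
Reactants: 6 ethyl 6-bromo-4,4-dimethylhex-2-ynoate
Product: 8 ethyl (2Z)-6-bromo-4,4-dimethyl-3-(prop-1-en-2-yl)hex-2-enoate, via alkenylcopper adduct 7 (not isolated)
Conditions: CH2=C(CH3)MgBr and CuBr·SMe2 (1:1, 1.5 equiv), THF, −78 °C; add 6; aq. NH4Cl at −78 °C
Reagents that add atoms: isopropenylmagnesium bromide, CC(=C)[Mg]Br
Why: Syn-carbocupration of the ynoate (organocopper conjugate addition) places the isopropenyl group (C4, C5 and its methyl) on C6 cis to copper, so cold protonation leaves the ester cis to the quaternary C1; this is named 2Z here because the tert-alkyl group outranks isopropenyl, and it is the 6E geometry of ring A.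

Step 6
Reactants: 8 ethyl (2Z)-6-bromo-4,4-dimethyl-3-(prop-1-en-2-yl)hex-2-enoate
Product: 9 ethyl (2E)-2-(2,6,6-trimethylcyclohex-2-en-1-ylidene)acetate
Conditions: Pd(OAc)2 (10 mol %), Xantphos (20 mol %), Cs2CO3 (2 equiv), PhH (0.02 M), blue LEDs (450 nm), rt, Ar
Reagents that add atoms: none
Why: Proposed new method: photoexcited zerovalent palladium (from Pd(OAc)2 and Xantphos) abstracts the bromine of 8 by single-electron transfer, the primary C3 radical adds to C4 (the unsubstituted δ-terminus of the dienoate C4=C5–C6=C7–CO2Et), the resulting C5–C6–C7 allyl radical is captured by the monovalent bromopalladium species as an allyl complex of divalent palladium, and β-hydride elimination from C4 restores C4=C5 while Cs2CO3 takes up HBr and returns zerovalent palladium. The closest known reaction type is the palladium-catalysed radical Heck cyclisation of unactivated alkyl halides under visible light or heat, known for exo closures and for tethered endo closures onto simple alkenes but not for a diene terminus of this kind. Ring A closes in the 6-endo-trig mode, and no stereocentre is formed. The step needs 6-endo over 5-exo selectivity, which is secured by the fully substituted C5, by the sp2 carbon C6 in the tether, by the gem-dimethyl group on C1 and by the polarity match between the nucleophilic alkyl radical and the electron-poor diene terminus. It needs hydrogen loss from C4 and not from the C5 methyl group, which is favoured because it gives the endocyclic, linearly conjugated dienoate and because reversible hydridopalladium addition can drain an exocyclic isomer into it. It also needs the C6=C7 geometry from step 5 to survive, which calls for fast capture of the allyl radical at room temperature.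

Step 7
Reactants: 9 ethyl (2E)-2-(2,6,6-trimethylcyclohex-2-en-1-ylidene)acetate
Product: 10 (2E)-2-(2,6,6-trimethylcyclohex-2-en-1-ylidene)ethan-1-ol
Conditions: i-Bu2AlH (2.2 equiv), CH2Cl2, −78 °C; aq. potassium sodium tartrate
Reagents that add atoms: none
Why: Ester reduction with i-Bu2AlH is a clean 1,2-reduction of the conjugated ester to the allylic alcohol and leaves the diene untouched.

Step 8
Reactants: 10 (2E)-2-(2,6,6-trimethylcyclohex-2-en-1-ylidene)ethan-1-ol
Product: 11 (2E)-2-(2,6,6-trimethylcyclohex-2-en-1-ylidene)acetaldehyde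
Conditions: MnO2 (excess), CH2Cl2, rt
Reagents that add atoms: none
Why: MnO2 oxidation is selective for allylic alcohols and neutral, so the exocyclic E double bond should be kept.

Step 9
Reactants: 11 (2E)-2-(2,6,6-trimethylcyclohex-2-en-1-ylidene)acetaldehyde
Product: 12 (2E,4E)-2-methyl-4-(2,6,6-trimethylcyclohex-2-en-1-ylidene)but-2-enal
Conditions: Ph3P=C(CH3)CHO, toluene, 90 °C
Reagents that add atoms: 2-(triphenylphosphoranylidene)propanal, CC(C=O)=P(c1ccccc1)(c1ccccc1)c1ccccc1
Why: Wittig olefination with the stabilised formyl ylide is E-selective and stops after one homologation because the product dienal is less electrophilic; it installs C9 with its methyl group and C10 as the aldehyde.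

**Linchpin (C11–C15)**

Step 10
Reactants: 13 (2E)-3-methylpent-2-en-4-yn-1-ol
Product: 14 (2E,4E)-3-methyl-5-(tributylstannyl)penta-2,4-dien-1-ol
Conditions: Bu3SnH, PdCl2(PPh3)2 (2 mol %), THF, 0 °C
Reagents that add atoms: tributyltin hydride, CCCC[SnH](CCCC)CCCC
Why: Palladium-catalysed hydrostannation adds Sn–H syn across the terminal alkyne with tin at the unhindered terminus, giving the (E)-alkenylstannane carbon that becomes C15.

Step 11
Reactants: 14 (2E,4E)-3-methyl-5-(tributylstannyl)penta-2,4-dien-1-ol
Product: 15 [(1E,3E)-5-bromo-3-methylpenta-1,3-dien-1-yl]tributylstannane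
Conditions: CBr4, PPh3, CH2Cl2, −20 °C; used crude
Reagents that add atoms: carbon tetrabromide, BrC(Br)(Br)Br
Why: Appel bromination is essentially neutral and should convert the primary allylic alcohol without protodestannylation.

Step 12
Reactants: 15 [(1E,3E)-5-bromo-3-methylpenta-1,3-dien-1-yl]tributylstannane
Product: 16 diethyl [(2E,4E)-3-methyl-5-(tributylstannyl)penta-2,4-dien-1-yl]phosphonate
Conditions: P(OEt)3 (neat), 90 °C
Reagents that add atoms: triethyl phosphite, CCOP(OCC)OCC
Why: Michaelis–Arbuzov reaction at the primary allylic bromide gives the phosphonate–stannane linchpin with the methyl group placed for C13.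

**Ring A C20 stannane**

Step 13
Reactants: 12 (2E,4E)-2-methyl-4-(2,6,6-trimethylcyclohex-2-en-1-ylidene)but-2-enal; 16 diethyl [(2E,4E)-3-methyl-5-(tributylstannyl)penta-2,4-dien-1-yl]phosphonate
Product: 18 tributyl[(1E,3E,5E,7E)-3,7-dimethyl-9-[(E)-2,6,6-trimethylcyclohex-2-en-1-ylidene]nona-1,3,5,7-tetraen-1-yl]stannane, via sodium stannylphosphonate carbanion 17 (not isolated)
Conditions: 16, NaN(SiMe3)2, THF, −78 °C; then 12, −78 → 0 °C, Ar, dim light
Reagents that add atoms: none
Why: Horner–Wadsworth–Emmons olefination of the allylic phosphonate carbanion with the enal forms C10=C11 E-selectively, and the non-nucleophilic amide base leaves the alkenylstannane intact.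

**Ring B half**

Step 14
Reactants: 19 2,2-dimethylcyclohexan-1-one
Product: 20 (2R)-N-[(1E)-2,2-dimethylcyclohexylidene]-2-(methoxymethyl)pyrrolidin-1-amine
Conditions: RAMP, p-TsOH (cat.), cyclohexane, reflux (Dean–Stark)
Reagents that add atoms: (R)-1-amino-2-(methoxymethyl)pyrrolidine (RAMP), COC[C@H]1CCCN1N
Why: Hydrazone formation places the amino group anti to the quaternary carbon and sets up the auxiliary-controlled alkylation at the only α-CH2.

Step 15
Reactants: 20 (2R)-N-[(1E)-2,2-dimethylcyclohexylidene]-2-(methoxymethyl)pyrrolidin-1-amine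
Product: 22 (2R)-2-(methoxymethyl)-N-[(6S)-2,2,6-trimethylcyclohexylidene]pyrrolidin-1-amine, via lithium azaenolate 21 (not isolated)
Conditions: LiN(i-Pr)2, THF, 0 °C; then MeI, −95 °C → rt
Reagents that add atoms: iodomethane, CI
Why: SAMP/RAMP-hydrazone alkylation: the chelated lithium azaenolate is methylated on the face left open by the methoxymethyl arm, and the established model for the RAMP series predicts the S configuration at the new centre (the later C5').

Step 16
Reactants: 22 (2R)-2-(methoxymethyl)-N-[(6S)-2,2,6-trimethylcyclohexylidene]pyrrolidin-1-amine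
Product: 23 (6S)-2,2,6-trimethylcyclohexan-1-one
Conditions: O3, CH2Cl2, −78 °C; Ar purge
Reagents that add atoms: ozone, [O-][O+]=O
Why: Ozonolytic hydrazone cleavage releases the ketone without acid or base, so the α-stereocentre should not epimerise.

Step 17
Reactants: 23 (6S)-2,2,6-trimethylcyclohexan-1-one
Product: 24 (6S)-1-ethynyl-2,2,6-trimethylcyclohexan-1-ol
Conditions: HC≡CMgBr, THF, 0 °C → rt; aq. NH4Cl work-up
Reagents that add atoms: ethynylmagnesium bromide, C#C[Mg]Br
Why: Grignard 1,2-addition of the weakly basic ethynyl reagent should outrun enolisation of the hindered ketone; the carbinol configuration is irrelevant because this carbon becomes sp2.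

Step 18
Reactants: 24 (6S)-1-ethynyl-2,2,6-trimethylcyclohexan-1-ol
Product: 25 (2E)-2-[(6S)-2,2,6-trimethylcyclohexylidene]acetaldehyde
Conditions: MoO2(acac)2 (1 mol %), AuCl(PPh3) (1 mol %), AgOTf (1 mol %), toluene, rt
Reagents that add atoms: none
Why: Meyer–Schuster rearrangement (formal 1,3-hydroxyl shift, then tautomerisation) gives the enal under mild conditions; the E isomer, with the formyl group on the CH(CH3) side, avoids allylic strain with the gem-dimethyl group and is the expected major product.

Step 19
Reactants: 25 (2E)-2-[(6S)-2,2,6-trimethylcyclohexylidene]acetaldehyde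
Product: 26 (2E,4E)-2-methyl-4-[(6S)-2,2,6-trimethylcyclohexylidene]but-2-enal
Conditions: Ph3P=C(CH3)CHO, toluene, 90 °C
Reagents that add atoms: 2-(triphenylphosphoranylidene)propanal, CC(C=O)=P(c1ccccc1)(c1ccccc1)c1ccccc1
Why: Wittig olefination with the stabilised ylide is E-selective, and the ylide is too weakly basic to deprotonate the γ-position that carries C5'.

**Ring B C20 iodide**

Step 20
Reactants: 16 diethyl [(2E,4E)-3-methyl-5-(tributylstannyl)penta-2,4-dien-1-yl]phosphonate
Product: 27 diethyl [(2E,4E)-5-iodo-3-methylpenta-2,4-dien-1-yl]phosphonate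
Conditions: I2 (1.0 equiv), CH2Cl2, 0 °C, dark
Reagents that add atoms: iodine, II
Why: Iododestannylation is an ipso substitution with retention of alkene geometry; carrying it out on the C5 linchpin instead of on a pentaenylstannane keeps iodine away from the long polyene and gives the iodo partner for the second half.

Step 21
Reactants: 26 (2E,4E)-2-methyl-4-[(6S)-2,2,6-trimethylcyclohexylidene]but-2-enal; 27 diethyl [(2E,4E)-5-iodo-3-methylpenta-2,4-dien-1-yl]phosphonate
Product: 29 (6S)-1-[(1E,2E,4E,6E,8E)-9-iodo-3,7-dimethylnona-2,4,6,8-tetraen-1-ylidene]-2,2,6-trimethylcyclohexane, via sodium iododienylphosphonate carbanion 28 (not isolated)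
Conditions: 27, NaN(SiMe3)2 (1.0 equiv, no excess), THF, −78 °C; then 26, −78 → 0 °C, Ar, dark
Reagents that add atoms: none
Why: Horner–Wadsworth–Emmons olefination forms C10'=C11' E-selectively; the (E)-alkenyl iodide has no hydrogen anti to iodine and no β-leaving-group relationship to the delocalised carbanion, so it should survive one equivalent of the amide base at low temperature, and preforming the carbanion with no excess base protects the vinylogously acidic C5' hydrogen.

**Union**

Step 22
Reactants: 18 tributyl[(1E,3E,5E,7E)-3,7-dimethyl-9-[(E)-2,6,6-trimethylcyclohex-2-en-1-ylidene]nona-1,3,5,7-tetraen-1-yl]stannane; 29 (6S)-1-[(1E,2E,4E,6E,8E)-9-iodo-3,7-dimethylnona-2,4,6,8-tetraen-1-ylidene]-2,2,6-trimethylcyclohexane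
Product: 30 (5'S,6E,6'E)-4,5'-retro-β,β-carotene
Conditions: Pd2(dba)3 (5 mol %), AsPh3 (40 mol %), NMP, rt → 40 °C, Ar, dark
Reagents that add atoms: none
Why: Stille cross-coupling joins C15 and C15' with retention of both alkene geometries under neutral conditions that the polyenes and the C5' stereocentre should tolerate.

**Compound list**
1 | 3,3-dimethyloxolan-2-one | CC1(C)CCOC1=O | starting material
2 | 3,3-dimethyloxolan-2-ol | CC1(C)CCOC1O | intermediate
3 | 3,3-dimethylpent-4-yn-1-ol | C#CC(C)(C)CCO | intermediate
4 | 5-bromo-3,3-dimethylpent-1-yne | C#CC(C)(C)CCBr | intermediate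
5 | (5-bromo-3,3-dimethylpent-1-yn-1-yl)lithium (lithium acetylide) | [Li]C#CC(C)(C)CCBr | intermediate
6 | ethyl 6-bromo-4,4-dimethylhex-2-ynoate | CCOC(=O)C#CC(C)(C)CCBr | intermediate
7 | ethyl 6-bromo-2-cuprio-4,4-dimethyl-3-(prop-1-en-2-yl)hex-2-enoate, copper cis to isopropenyl (alkenylcopper adduct) | CCOC(=O)/C([Cu])=C(/C(C)=C)C(C)(C)CCBr | intermediate
8 | ethyl (2Z)-6-bromo-4,4-dimethyl-3-(prop-1-en-2-yl)hex-2-enoate | CCOC(=O)/C=C(/C(C)=C)C(C)(C)CCBr | intermediate
9 | ethyl (2E)-2-(2,6,6-trimethylcyclohex-2-en-1-ylidene)acetate | CCOC(=O)/C=C1/C(C)=CCCC1(C)C | intermediate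
10 | (2E)-2-(2,6,6-trimethylcyclohex-2-en-1-ylidene)ethan-1-ol | OC/C=C1/C(C)=CCCC1(C)C | intermediate
11 | (2E)-2-(2,6,6-trimethylcyclohex-2-en-1-ylidene)acetaldehyde | O=C/C=C1/C(C)=CCCC1(C)C | intermediate
12 | (2E,4E)-2-methyl-4-(2,6,6-trimethylcyclohex-2-en-1-ylidene)but-2-enal | O=C/C(C)=C/C=C1/C(C)=CCCC1(C)C | intermediate
13 | (2E)-3-methylpent-2-en-4-yn-1-ol | C#C/C(C)=C/CO | starting material
14 | (2E,4E)-3-methyl-5-(tributylstannyl)penta-2,4-dien-1-ol | CCCC[Sn](CCCC)(CCCC)/C=C/C(C)=C/CO | intermediate
15 | [(1E,3E)-5-bromo-3-methylpenta-1,3-dien-1-yl]tributylstannane | CCCC[Sn](CCCC)(CCCC)/C=C/C(C)=C/CBr | intermediate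
16 | diethyl [(2E,4E)-3-methyl-5-(tributylstannyl)penta-2,4-dien-1-yl]phosphonate | CCOP(=O)(OCC)C/C=C(C)/C=C/[Sn](CCCC)(CCCC)CCCC | intermediate
17 | sodium carbanion of 16 (sodium stannylphosphonate carbanion) | [Na+].CCOP(=O)(OCC)[CH-]/C=C(C)/C=C/[Sn](CCCC)(CCCC)CCCC | intermediate
18 | tributyl[(1E,3E,5E,7E)-3,7-dimethyl-9-[(E)-2,6,6-trimethylcyclohex-2-en-1-ylidene]nona-1,3,5,7-tetraen-1-yl]stannane | CCCC[Sn](CCCC)(CCCC)/C=C/C(C)=C/C=C/C(C)=C/C=C1/C(C)=CCCC1(C)C | intermediate
19 | 2,2-dimethylcyclohexan-1-one | CC1(C)CCCCC1=O | starting material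
20 | (2R)-N-[(1E)-2,2-dimethylcyclohexylidene]-2-(methoxymethyl)pyrrolidin-1-amine | COC[C@H]1CCCN1/N=C1\CCCCC1(C)C | intermediate
21 | lithium azaenolate of 20 | COC[C@H]1CCCN1N([Li])C1=CCCCC1(C)C | intermediate
22 | (2R)-2-(methoxymethyl)-N-[(6S)-2,2,6-trimethylcyclohexylidene]pyrrolidin-1-amine | COC[C@H]1CCCN1N=C1[C@@H](C)CCCC1(C)C | intermediate
23 | (6S)-2,2,6-trimethylcyclohexan-1-one | O=C1[C@@H](C)CCCC1(C)C | intermediate
24 | (6S)-1-ethynyl-2,2,6-trimethylcyclohexan-1-ol (C1 epimers) | C#CC1(O)[C@@H](C)CCCC1(C)C | intermediate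
25 | (2E)-2-[(6S)-2,2,6-trimethylcyclohexylidene]acetaldehyde | O=C/C=C1\[C@@H](C)CCCC1(C)C | intermediate
26 | (2E,4E)-2-methyl-4-[(6S)-2,2,6-trimethylcyclohexylidene]but-2-enal | O=C/C(C)=C/C=C1\[C@@H](C)CCCC1(C)C | intermediate
27 | diethyl [(2E,4E)-5-iodo-3-methylpenta-2,4-dien-1-yl]phosphonate | CCOP(=O)(OCC)C/C=C(C)/C=C/I | intermediate
28 | sodium carbanion of 27 (sodium iododienylphosphonate carbanion) | [Na+].CCOP(=O)(OCC)[CH-]/C=C(C)/C=C/I | intermediate
29 | (6S)-1-[(1E,2E,4E,6E,8E)-9-iodo-3,7-dimethylnona-2,4,6,8-tetraen-1-ylidene]-2,2,6-trimethylcyclohexane | I/C=C/C(C)=C/C=C/C(C)=C/C=C1\[C@@H](C)CCCC1(C)C | intermediate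
30 | (5'S,6E,6'E)-4,5'-retro-β,β-carotene (all-E chain) | CC1=CCCC(C)(C)\C1=C/C=C(C)/C=C/C=C(C)/C=C/C=C/C(C)=C/C=C/C(C)=C/C=C1\[C@@H](C)CCCC1(C)C | target

**Step count and risks**

Total step count: 22. Longest linear sequence: 11 steps (steps 1–9, 13 and 22).

Steps most likely to fail:

1. Step 6. The open-chain C3 radical may be recaptured by palladium and lose a β-hydrogen before it cyclises, hydrogen may be lost from the C5 methyl group instead of from C4, or the allyl intermediate may rotate about C6–C7 and erode the 6E geometry. The fallback closes ring A by metathesis at C4=C5 instead and sets out from 8. Nickel-catalysed reductive cross-electrophile coupling of 8 with vinyl bromide (NiBr2(dme), 4,4'-di-tert-butyl-2,2'-bipyridine, Zn, DMA, rt) should give ethyl (2Z)-4,4-dimethyl-3-(prop-1-en-2-yl)octa-2,7-dienoate F1. Ring-closing metathesis of F1 between the terminal vinyl group and the isopropenyl group (second-generation Hoveyda–Grubbs catalyst, toluene, 80 °C) should then give the ring with loss of ethene and return to the route at 9.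

2. Step 22. The pentaenyl iodide may isomerise or decompose before coupling, transmetalation of the long polyenylstannane may be slow, and stannane homocoupling may compete. The fallback replaces the metal-catalysed union by two olefinations and sets out from 16. Oxidative homocoupling of 16 with CuCl2 (DMF, rt) should give tetraethyl [(2E,4E,6E,8E)-3,8-dimethyldeca-2,4,6,8-tetraene-1,10-diyl]bis(phosphonate) F2. Deprotonation of an excess of F2 with one equivalent of NaN(SiMe3)2 (THF, −78 °C) should give the monosodium carbanion of the bisphosphonate F3. Horner–Wadsworth–Emmons reaction of F3 with 12 should give diethyl [(2E,4E,6E,8E,10E,12E)-3,8,12-trimethyl-14-[(E)-2,6,6-trimethylcyclohex-2-en-1-ylidene]tetradeca-2,4,6,8,10,12-hexaen-1-yl]phosphonate F4. Its sodium carbanion F5 (NaN(SiMe3)2, THF, −78 °C) should react with 26 in a second Horner–Wadsworth–Emmons reaction and return to the route at 30.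

3. Step 18. Rupe-type dehydration of the hindered tertiary carbinol may compete, E/Z control at the exocyclic double bond may be incomplete, and C5' may erode through dienol formation. The fallback uses an oxidative allylic transposition and sets out from 23. Addition of vinylmagnesium bromide (THF, 0 °C) should give (6S)-1-ethenyl-2,2,6-trimethylcyclohexan-1-ol F6. Babler–Dauben oxidative 1,3-transposition of F6 with pyridinium chlorochromate (CH2Cl2, rt) should return to the route at 25.

**Further compounds**
F1 | step 6 | ethyl (2Z)-4,4-dimethyl-3-(prop-1-en-2-yl)octa-2,7-dienoate | CCOC(=O)/C=C(/C(C)=C)C(C)(C)CCC=C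
F2 | step 22 | tetraethyl [(2E,4E,6E,8E)-3,8-dimethyldeca-2,4,6,8-tetraene-1,10-diyl]bis(phosphonate) | CCOP(=O)(OCC)C/C=C(C)/C=C/C=C/C(C)=C/CP(=O)(OCC)OCC
F3 | step 22 | monosodium carbanion of the bisphosphonate F2 | [Na+].CCOP(=O)(OCC)[CH-]/C=C(C)/C=C/C=C/C(C)=C/CP(=O)(OCC)OCC
F4 | step 22 | diethyl [(2E,4E,6E,8E,10E,12E)-3,8,12-trimethyl-14-[(E)-2,6,6-trimethylcyclohex-2-en-1-ylidene]tetradeca-2,4,6,8,10,12-hexaen-1-yl]phosphonate | CCOP(=O)(OCC)C/C=C(C)/C=C/C=C/C(C)=C/C=C/C(C)=C/C=C1/C(C)=CCCC1(C)C
F5 | step 22 | sodium carbanion of F4 | [Na+].CCOP(=O)(OCC)[CH-]/C=C(C)/C=C/C=C/C(C)=C/C=C/C(C)=C/C=C1/C(C)=CCCC1(C)C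
F6 | step 18 | (6S)-1-ethenyl-2,2,6-trimethylcyclohexan-1-ol | C=CC1(O)[C@@H](C)CCCC1(C)C
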